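Start from the vessel: a closed, stirred flask in which solid substrate and enzyme stand together, and from which you want the target at 20 h.

| flask | solid substrate | enzyme | remark | time |
|---|---|---|---|---|
| Saturday's | 20 mM | 2 µM | the very flask that is asked about, followed so far |  |
| Wednesday's | 20 mM | 1 µM | run made earlier |  |
| flask | 20 mM | 2.0 µM |  | 20 h |

| run | time / h | target / % | solid substrate / % |
|---|---|---|---|
| Saturday's | 0.333 | 0 | 98.5 |
| Saturday's | 0.833 | 0 | 98.2 |
| Saturday's | 1.50 | 0 | 93.1 |
| Saturday's | 2.50 | 0.9 | 88.7 |
| Wednesday's | 1.00 | 0.6 | 96.8 |
| Wednesday's | 2.50 | 0.3 | 88.5 |
| Wednesday's | 6.00 | 2.2 | 77.5 |
| Wednesday's | 15.0 | 12.1 | 57.1 |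

(standard deviation of a reading: 1 percentage point)

- given per volume of solution although it is solid: solid substrate
- at the start none of the solid substrate is in solution

- south: doubling the amount of enzyme, all else as stated
- south-west: doubling the dissolution coefficient of the solid substrate, all else as stated
- south-east: doubling the solubility of the solid substrate, all else as stated

* the target standing at 20 h, as a percentage of the solid substrate charged
* the change that raises the amount of target at 20 h, in percent of the solid substrate charged most ("none" if none brings more than 2 percentage points) (south / south-west / south-east / none)
* amount of target at 20 h, in percent of the solid substrate charged, after south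

Try the bench rule first and count all solid gone as target made: in Wednesday's run at 15.0 h the solid has lost 42.9%, yet the target reads 12.1%, a ratio of 0.282, and the rule needs that ratio near 1. So write the balance of the solid substrate instead: what was charged is solid plus dissolved plus target, and the gap gives a dissolved part of 20.3% at 6.00 h and 30.8% at 15.0 h.

Divide Wednesday's gain of 9.9 percentage points over those 9.00 h by the mean dissolved part and by the enzyme, and read 0.0431 h⁻¹ µM⁻¹, a pseudo-first-order constant while the enzyme stays as charged. Assume proportion to enzyme, and Saturday's 2.0 µM gives 11.6 h, the clearing time: target gained in a stretch is the mean dissolved part times the stretch, divided by this time. Guess Saturday's mean dissolved part at Wednesday's 20.3%, and commit to 35.0%.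

The forecast gives 32% (from 27% to 37%), which stands lower than this reckoning; after south it gives 50% (from 41% to 58%), and it picks south-east, “assuming the enzyme does not saturate”.

Saturday's flask gives 33.9%, and 51.8% after south; the best change is south-east, gaining 26 points against 18 points for south and 14 points for south-west.

    starting material + enzyme → target + enzyme, rate k1*[starting material]*[enzyme]/(1 + ([starting material]/Km1)) (27.0 mM, k = 52000 M⁻¹ h⁻¹)
    solid substrate ⇌ starting material, rate k2*(cs2 - [starting material]) while solid is left; crystals form when [starting material] > cs2 (solubility = 10.0 mM, k = 0.0950 h⁻¹)

A run of south-east gaining less than the 18 points of south, which is 8.4 points below its gain here, would overturn that choice. In Saturday's flask, starting material, which is the dissolved part, stands at 21.5% at 10.0 h and 25.2% at 20.0 h, so the clearing time gives a gain of 20 points, and the target gains 21 points. Read the same flask at 12 h instead: starting material stands at 22.8%, so the 12.8% of target at 10.0 h should become 16.7%, and that reading holds 16.8%.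

(The data are calculated on assumed constants; noise was put on by code.)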